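**Retrosynthetic overview**
1. Last skeletal bond: the O–C(lactate) bond of the C1 ester, made with inversion by SN2 O-alkylation of the C1 carboxylate with the triflate of the (S)-hydroxy ester; only O-debenzylation follows.
2. The C1 carboxylate and free 8-OH come from hydrolysis of a five-membered aryl lactone (O8–C(=O)–C1) that holds C1 and C2 cis.
3. The six-membered carbocycle is closed on that lactone in one pot: Michael addition (C1–C2, sets C2), then intramolecular Horner–Wadsworth–Emmons olefination (C3=C4), between a 2-coumaranone-4-carbaldehyde and an α-phosphonocinnamate already esterified (retention) with the same (S)-hydroxy ester.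
4. Lactone donor from 4-(benzyloxy)-3-hydroxybenzaldehyde (O-allylation, Claisen, ozonolysis, lactol oxidation); the single chiral building block from L-DOPA.
5. Ring order: arenes bought; lactone ring (C–O) first; carbocycle second; lactone opened again before the last C–O bond.

Assumption: the SMILES is taken literally, i.e. (1S,2S) with the C1 ester and C2 aryl cis, an (S)-lactate on the C3 carboxyl and an (R)-lactate on the C1 carboxyl; ring atoms are numbered as in 1,2-dihydronaphthalene.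

**Route**

Step 1
Reactants: 1 L-DOPA
Product: 2 (S)-3-(3,4-dihydroxyphenyl)-2-hydroxypropanoic acid
Conditions: NaNO2, 1 M aq. H2SO4, 0 °C → rt, N2
Reagents that add atoms: water, O
Why: Diazotization of the α-amino acid goes with net retention (the carboxylate displaces N2 to an α-lactone that water opens, a double inversion), so the (S) centre of L-DOPA is carried into the hydroxy acid.

Step 2
Reactants: 2 (S)-3-(3,4-dihydroxyphenyl)-2-hydroxypropanoic acid
Product: 3 methyl (S)-3-(3,4-dihydroxyphenyl)-2-hydroxypropanoate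
Conditions: MeOH, H2SO4 (cat.), reflux
Reagents that add atoms: methanol, CO
Why: Fischer esterification, which does not touch the stereocentre or the catechol.

Step 3
Reactants: 3 methyl (S)-3-(3,4-dihydroxyphenyl)-2-hydroxypropanoate
Product: 4 methyl (S)-3-[3,4-bis(benzyloxy)phenyl]-2-hydroxypropanoate
Conditions: BnBr (2.1 equiv), K2CO3, acetone, reflux
Reagents that add atoms: benzyl bromide, BrCc1ccccc1
Why: Williamson ether synthesis in which carbonate deprotonates only the two phenols, so the secondary alcohol stays free.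

Step 4
Reactants: 4 methyl (S)-3-[3,4-bis(benzyloxy)phenyl]-2-hydroxypropanoate; 5 diethylphosphonoacetic acid
Product: 6 methyl (S)-3-[3,4-bis(benzyloxy)phenyl]-2-{[(diethoxyphosphoryl)acetyl]oxy}propanoate
Conditions: DCC, DMAP (10 mol%), CH2Cl2, 0 °C → rt
Reagents that add atoms: none
Why: Steglich esterification forms the acyl C–O bond without breaking the carbinol C–O bond, so the (S) configuration is retained.

Step 5
Reactants: 6 methyl (S)-3-[3,4-bis(benzyloxy)phenyl]-2-{[(diethoxyphosphoryl)acetyl]oxy}propanoate; 7 3,4-bis(benzyloxy)benzaldehyde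
Product: 8 methyl (S)-3-[3,4-bis(benzyloxy)phenyl]-2-{[(E)-3-[3,4-bis(benzyloxy)phenyl]-2-(diethoxyphosphoryl)prop-2-enoyl]oxy}propanoate
Conditions: TiCl4, N-methylmorpholine, THF, 0 °C → rt
Reagents that add atoms: none
Why: Knoevenagel condensation of a phosphonoacetate under TiCl4/amine conditions, which gives the E alkene (aryl trans to phosphorus) at low temperature without disturbing the lactate centre.

Step 6
Reactants: 9 4-(benzyloxy)-3-hydroxybenzaldehyde; 10 allyl bromide
Product: 11 3-(allyloxy)-4-(benzyloxy)benzaldehyde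
Conditions: K2CO3, DMF, 50 °C
Reagents that add atoms: none
Why: Williamson O-allylation of the only free phenol.

Step 7
Reactants: 11 3-(allyloxy)-4-(benzyloxy)benzaldehyde
Product: 12 2-allyl-4-(benzyloxy)-3-hydroxybenzaldehyde
Conditions: PhNEt2, 200 °C, sealed tube
Reagents that add atoms: none
Why: Aromatic Claisen rearrangement, which can only deliver the allyl group to C2 because the other ortho position carries the benzyloxy group.

Step 8
Reactants: 12 2-allyl-4-(benzyloxy)-3-hydroxybenzaldehyde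
Product: 14 7-(benzyloxy)-2-oxo-2,3-dihydro-1-benzofuran-4-carbaldehyde, via lactol 13 (not isolated)
Conditions: O3, CH2Cl2, −78 °C; PPh3 (1.05 equiv), −78 °C → rt; then TEMPO (10 mol%), PhI(OAc)2, rt
Reagents that add atoms: ozone, [O-][O+]=O
Why: Ozonolysis of the terminal alkene gives an arylacetaldehyde that closes onto the ortho phenol as a five-membered lactol, and TEMPO/PhI(OAc)2 oxidises this lactol to the lactone while the aryl aldehyde is inert under anhydrous conditions.

Step 9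
Reactants: 14 7-(benzyloxy)-2-oxo-2,3-dihydro-1-benzofuran-4-carbaldehyde; 8 methyl (S)-3-[3,4-bis(benzyloxy)phenyl]-2-{[(E)-3-[3,4-bis(benzyloxy)phenyl]-2-(diethoxyphosphoryl)prop-2-enoyl]oxy}propanoate
Product: 16 (2S)-3-[3,4-bis(benzyloxy)phenyl]-1-methoxy-1-oxopropan-2-yl (2aS,3S)-8-(benzyloxy)-3-[3,4-bis(benzyloxy)phenyl]-2-oxo-2a,3-dihydro-2H-naphtho[1,8-bc]furan-4-carboxylate, via Michael adduct 15 (not isolated)
Conditions: 14 added over 2 h to 8 (1.2 equiv), Mg(OTf)2 (10 mol%), tBu-BOX (11 mol%, whichever enantiomer gives 16), N-methylmorpholine (20 mol%), 4 Å MS, CH2Cl2, −20 °C; then LiCl, DBU (1.5 equiv), MeCN, 0 °C; AcOH quench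
Reagents that add atoms: none
Why: Proposed new method: an enantioselective Michael addition/intramolecular Horner–Wadsworth–Emmons annulation in which chiral divalent magnesium chelates the P=O/C=O pair of 8 (raising its β-electrophilicity above that of the aldehyde of 14 and shielding one face) while the amine enolises the acidic lactone CH2, so the ligand sets C2 as S (ligand sense to be established by experiment, both enantiomers are equally available, and 16 and its ring epimer are separable diastereomers because of the resident lactate), after which LiCl/DBU closes C3=C4 under Masamune–Roush conditions and the acidic lactone C–H equilibrates to the cis isomer (C2 aryl pseudoaxial to avoid A(1,2) strain with the C3 ester, and kinetic protonation anti to the aryl gives the same result); the closest known reactions are chiral Lewis-acid-catalysed Michael additions to chelating alkylidene malonates and base-mediated tandem Michael/HWE annulations of vinylphosphonates.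

Step 10
Reactants: 16 the tricyclic cis-lactone named in step 9; 4 methyl (S)-3-[3,4-bis(benzyloxy)phenyl]-2-hydroxypropanoate
Product: 19 1-[(2R)-3-[3,4-bis(benzyloxy)phenyl]-1-methoxy-1-oxopropan-2-yl] 3-[(2S)-3-[3,4-bis(benzyloxy)phenyl]-1-methoxy-1-oxopropan-2-yl] (1S,2S)-7-(benzyloxy)-2-[3,4-bis(benzyloxy)phenyl]-8-hydroxy-1,2-dihydronaphthalene-1,3-dicarboxylate, via cesium carboxylate 17 (not isolated), via triflate 18 (not isolated)
Conditions: 16, CsHCO3 (1.1 equiv), DMAP (10 mol%), THF/H2O 4:1, rt, then evaporate and dry by toluene azeotrope; separately 4 (1.3 equiv), Tf2O, 2,6-lutidine, CH2Cl2, −78 °C; combine in DMF/CH2Cl2, −40 → 0 °C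
Reagents that add atoms: water, O
Why: DMAP-catalysed hydrolysis at bicarbonate pH cleaves only the phenolic lactone (driven by carboxylate formation, C1 stays cis), and the cesium carboxylate then displaces the α-triflate in an SN2 O-alkylation with clean inversion, turning (S)-4 into the (R)-lactate ester while the un-ionised 8-OH is untouched and no acyl activation occurs that would simply reclose the lactone.

Step 11
Reactants: 19 the hepta-O-benzyl diester named in step 10
Product: 20 1-[(2R)-3-(3,4-dihydroxyphenyl)-1-methoxy-1-oxopropan-2-yl] 3-[(2S)-3-(3,4-dihydroxyphenyl)-1-methoxy-1-oxopropan-2-yl] (1S,2S)-2-(3,4-dihydroxyphenyl)-7,8-dihydroxy-1,2-dihydronaphthalene-1,3-dicarboxylate (CNP0237075.1)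
Conditions: BCl3 (20 equiv), pentamethylbenzene (25 equiv), CH2Cl2, −78 °C; MeOH/CHCl3 quench at −78 °C
Reagents that add atoms: none
Why: Lewis-acid O-debenzylation with a non-basic cation scavenger cleaves all seven aryl benzyl ethers at −78 °C and leaves the four esters, the C3=C4 alkene (which hydrogenolysis would reduce) and the epimerisable C1 centre alone.

**Compound list**
1 | L-DOPA, (S)-2-amino-3-(3,4-dihydroxyphenyl)propanoic acid | N[C@@H](Cc1ccc(O)c(O)c1)C(=O)O | starting material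
2 | (S)-3-(3,4-dihydroxyphenyl)-2-hydroxypropanoic acid | O[C@@H](Cc1ccc(O)c(O)c1)C(=O)O | intermediate
3 | methyl (S)-3-(3,4-dihydroxyphenyl)-2-hydroxypropanoate | COC(=O)[C@H](Cc1ccc(O)c(O)c1)O | intermediate
4 | methyl (S)-3-[3,4-bis(benzyloxy)phenyl]-2-hydroxypropanoate | COC(=O)[C@H](Cc1ccc(OCc2ccccc2)c(OCc2ccccc2)c1)O | intermediate
5 | diethylphosphonoacetic acid | CCOP(=O)(CC(=O)O)OCC | starting material
6 | methyl (S)-3-[3,4-bis(benzyloxy)phenyl]-2-{[(diethoxyphosphoryl)acetyl]oxy}propanoate | COC(=O)[C@H](Cc1ccc(OCc2ccccc2)c(OCc2ccccc2)c1)OC(=O)CP(=O)(OCC)OCC | intermediate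
7 | 3,4-bis(benzyloxy)benzaldehyde | O=Cc1ccc(OCc2ccccc2)c(OCc2ccccc2)c1 | starting material
8 | methyl (S)-3-[3,4-bis(benzyloxy)phenyl]-2-{[(E)-3-[3,4-bis(benzyloxy)phenyl]-2-(diethoxyphosphoryl)prop-2-enoyl]oxy}propanoate | COC(=O)[C@H](Cc1ccc(OCc2ccccc2)c(OCc2ccccc2)c1)OC(=O)/C(=C\c1ccc(OCc2ccccc2)c(OCc2ccccc2)c1)P(=O)(OCC)OCC | intermediate
9 | 4-(benzyloxy)-3-hydroxybenzaldehyde | O=Cc1ccc(OCc2ccccc2)c(O)c1 | starting material
10 | allyl bromide | C=CCBr | starting material
11 | 3-(allyloxy)-4-(benzyloxy)benzaldehyde | O=Cc1ccc(OCc2ccccc2)c(OCC=C)c1 | intermediate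
12 | 2-allyl-4-(benzyloxy)-3-hydroxybenzaldehyde | O=Cc1ccc(OCc2ccccc2)c(O)c1CC=C | intermediate
13 | 7-(benzyloxy)-2-hydroxy-2,3-dihydro-1-benzofuran-4-carbaldehyde (lactol, both epimers) | O=Cc1ccc(OCc2ccccc2)c2OC(O)Cc12 | intermediate
14 | 7-(benzyloxy)-2-oxo-2,3-dihydro-1-benzofuran-4-carbaldehyde | O=Cc1ccc(OCc2ccccc2)c2OC(=O)Cc12 | intermediate
15 | methyl (S)-3-[3,4-bis(benzyloxy)phenyl]-2-{[(3S)-3-[3,4-bis(benzyloxy)phenyl]-3-[7-(benzyloxy)-4-formyl-2-oxo-2,3-dihydro-1-benzofuran-3-yl]-2-(diethoxyphosphoryl)propanoyl]oxy}propanoate (mixture at the lactone CH and the phosphonate carbon) | COC(=O)[C@H](Cc1ccc(OCc2ccccc2)c(OCc2ccccc2)c1)OC(=O)C(P(=O)(OCC)OCC)[C@H](c1ccc(OCc2ccccc2)c(OCc2ccccc2)c1)C1C(=O)Oc2c(OCc3ccccc3)ccc(C=O)c12 | intermediate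
16 | (2S)-3-[3,4-bis(benzyloxy)phenyl]-1-methoxy-1-oxopropan-2-yl (2aS,3S)-8-(benzyloxy)-3-[3,4-bis(benzyloxy)phenyl]-2-oxo-2a,3-dihydro-2H-naphtho[1,8-bc]furan-4-carboxylate (H2a and H3 cis) | COC(=O)[C@H](Cc1ccc(OCc2ccccc2)c(OCc2ccccc2)c1)OC(=O)C1=Cc2ccc(OCc3ccccc3)c3c2[C@@H](C(=O)O3)[C@H]1c1ccc(OCc2ccccc2)c(OCc2ccccc2)c1 | intermediate
17 | cesium (1S,2S)-7-(benzyloxy)-2-[3,4-bis(benzyloxy)phenyl]-8-hydroxy-3-({[(2S)-3-[3,4-bis(benzyloxy)phenyl]-1-methoxy-1-oxopropan-2-yl]oxy}carbonyl)-1,2-dihydronaphthalene-1-carboxylate | COC(=O)[C@H](Cc1ccc(OCc2ccccc2)c(OCc2ccccc2)c1)OC(=O)C1=Cc2ccc(OCc3ccccc3)c(O)c2[C@@H](C(=O)[O-])[C@H]1c1ccc(OCc2ccccc2)c(OCc2ccccc2)c1.[Cs+] | intermediate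
18 | methyl (S)-3-[3,4-bis(benzyloxy)phenyl]-2-{[(trifluoromethyl)sulfonyl]oxy}propanoate | COC(=O)[C@H](Cc1ccc(OCc2ccccc2)c(OCc2ccccc2)c1)OS(=O)(=O)C(F)(F)F | intermediate
19 | 1-[(2R)-3-[3,4-bis(benzyloxy)phenyl]-1-methoxy-1-oxopropan-2-yl] 3-[(2S)-3-[3,4-bis(benzyloxy)phenyl]-1-methoxy-1-oxopropan-2-yl] (1S,2S)-7-(benzyloxy)-2-[3,4-bis(benzyloxy)phenyl]-8-hydroxy-1,2-dihydronaphthalene-1,3-dicarboxylate | COC(=O)[C@H](Cc1ccc(OCc2ccccc2)c(OCc2ccccc2)c1)OC(=O)C1=Cc2ccc(OCc3ccccc3)c(O)c2[C@@H](C(=O)O[C@H](Cc2ccc(OCc3ccccc3)c(OCc3ccccc3)c2)C(=O)OC)[C@H]1c1ccc(OCc2ccccc2)c(OCc2ccccc2)c1 | intermediate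
20 | CNP0237075.1, 1-[(2R)-3-(3,4-dihydroxyphenyl)-1-methoxy-1-oxopropan-2-yl] 3-[(2S)-3-(3,4-dihydroxyphenyl)-1-methoxy-1-oxopropan-2-yl] (1S,2S)-2-(3,4-dihydroxyphenyl)-7,8-dihydroxy-1,2-dihydronaphthalene-1,3-dicarboxylate | COC(=O)[C@H](Cc1ccc(O)c(O)c1)OC(=O)C1=Cc2ccc(O)c(O)c2[C@@H](C(=O)O[C@H](Cc2ccc(O)c(O)c2)C(=O)OC)[C@H]1c1ccc(O)c(O)c1 | target

**Step count**
Total: 11 steps. Longest linear sequence: 8 steps (steps 1, 2, 3, 4, 5, 9, 10, 11).

**Three steps most likely to fail**

Step 9 (the proposed new step). Compound 14 carries both an acidic CH2 and an aldehyde and can self-condense, 8 is a weak electron-rich acceptor, and the level and sense of induction are untested. The fallback uses known chemistry, sets out from 14, 7 and 4 and comes back at 16. Aldehyde 7 is homologated by a Wittig reaction with Ph3P=CHCHO (toluene, 80 °C) to (E)-3-[3,4-bis(benzyloxy)phenyl]prop-2-enal F1. Lactone 14 and F1 are then combined with (R)-α,α-diphenylprolinol trimethylsilyl ether (20 mol%) and PhCO2H in toluene; iminium Michael addition (the catalyst shields one enal face, giving 3S) followed by enamine aldol condensation onto the aryl aldehyde is an established organocatalytic domino route to 1,2-dihydronaphthalene-3-carbaldehydes and gives (2aS,3S)-8-(benzyloxy)-3-[3,4-bis(benzyloxy)phenyl]-2-oxo-2a,3-dihydro-2H-naphtho[1,8-bc]furan-4-carbaldehyde F2. Pinnick oxidation (NaClO2, NaH2PO4, 2-methyl-2-butene, tBuOH/H2O) gives the corresponding 4-carboxylic acid F3, and DCC/DMAP esterification with 4 gives 16.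

Step 10. The risks are partial cleavage of the other esters during lactone hydrolysis, and elimination or racemisation of triflate 18 (an electron-rich β-aryl α-triflyloxy ester). The fallback sets out from 16 and comes back at 19 and avoids both the sulfonate and the metal carboxylate. Lactone 16 is hydrolysed as in the route and acidified to pH 4 to give the free (1S,2S)-7-(benzyloxy)-2-[3,4-bis(benzyloxy)phenyl]-8-hydroxy-3-({[(2S)-3-[3,4-bis(benzyloxy)phenyl]-1-methoxy-1-oxopropan-2-yl]oxy}carbonyl)-1,2-dihydronaphthalene-1-carboxylic acid F4. F4 is then coupled with 4 by Mitsunobu redox condensation (PPh3, DIAD, THF, −20 → 0 °C, with the acid added last to the pre-formed oxyphosphorane so that no acyloxyphosphonium can reclose the lactone). The carboxylic acid (pKa about 4) reacts in preference to the phenol and the carbinol centre is inverted to R, giving 19.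

Step 11. Seven benzyl ethers must fall from a product whose free 8-OH sits next to the C1 ester, so BCl3 could trigger relactonisation with loss of the lactate. The fallback sets out from 16 and 3 and comes back at 20; it moves the debenzylation to the lactone stage, where that ester is not yet present. Treating 16 with BCl3/pentamethylbenzene (CH2Cl2, −78 °C) gives (2S)-3-(3,4-dihydroxyphenyl)-1-methoxy-1-oxopropan-2-yl (2aS,3S)-3-(3,4-dihydroxyphenyl)-8-hydroxy-2-oxo-2a,3-dihydro-2H-naphtho[1,8-bc]furan-4-carboxylate F5. Hydrolysis with CsHCO3/DMAP in degassed THF/H2O and acidification gives (1S,2S)-2-(3,4-dihydroxyphenyl)-7,8-dihydroxy-3-({[(2S)-3-(3,4-dihydroxyphenyl)-1-methoxy-1-oxopropan-2-yl]oxy}carbonyl)-1,2-dihydronaphthalene-1-carboxylic acid F6. A chemoselective Mitsunobu esterification of F6 with the unprotected (S)-hydroxy ester 3 (PPh3, DIAD, THF, 0 °C; carboxylic acids are alkylated ahead of catechol OH groups, as in ester syntheses from free caffeic acid) inverts the carbinol centre to R and gives 20 directly.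

**Further compounds**
F1 | step 9 | (E)-3-[3,4-bis(benzyloxy)phenyl]prop-2-enal | O=C/C=C/c1ccc(OCc2ccccc2)c(OCc2ccccc2)c1
F2 | step 9 | (2aS,3S)-8-(benzyloxy)-3-[3,4-bis(benzyloxy)phenyl]-2-oxo-2a,3-dihydro-2H-naphtho[1,8-bc]furan-4-carbaldehyde | O=CC1=Cc2ccc(OCc3ccccc3)c3c2[C@@H](C(=O)O3)[C@H]1c1ccc(OCc2ccccc2)c(OCc2ccccc2)c1
F3 | step 9 | (2aS,3S)-8-(benzyloxy)-3-[3,4-bis(benzyloxy)phenyl]-2-oxo-2a,3-dihydro-2H-naphtho[1,8-bc]furan-4-carboxylic acid | OC(=O)C1=Cc2ccc(OCc3ccccc3)c3c2[C@@H](C(=O)O3)[C@H]1c1ccc(OCc2ccccc2)c(OCc2ccccc2)c1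
F4 | step 10 | (1S,2S)-7-(benzyloxy)-2-[3,4-bis(benzyloxy)phenyl]-8-hydroxy-3-({[(2S)-3-[3,4-bis(benzyloxy)phenyl]-1-methoxy-1-oxopropan-2-yl]oxy}carbonyl)-1,2-dihydronaphthalene-1-carboxylic acid | COC(=O)[C@H](Cc1ccc(OCc2ccccc2)c(OCc2ccccc2)c1)OC(=O)C1=Cc2ccc(OCc3ccccc3)c(O)c2[C@@H](C(=O)O)[C@H]1c1ccc(OCc2ccccc2)c(OCc2ccccc2)c1
F5 | step 11 | (2S)-3-(3,4-dihydroxyphenyl)-1-methoxy-1-oxopropan-2-yl (2aS,3S)-3-(3,4-dihydroxyphenyl)-8-hydroxy-2-oxo-2a,3-dihydro-2H-naphtho[1,8-bc]furan-4-carboxylate | COC(=O)[C@H](Cc1ccc(O)c(O)c1)OC(=O)C1=Cc2ccc(O)c3c2[C@@H](C(=O)O3)[C@H]1c1ccc(O)c(O)c1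
F6 | step 11 | (1S,2S)-2-(3,4-dihydroxyphenyl)-7,8-dihydroxy-3-({[(2S)-3-(3,4-dihydroxyphenyl)-1-methoxy-1-oxopropan-2-yl]oxy}carbonyl)-1,2-dihydronaphthalene-1-carboxylic acid | COC(=O)[C@H](Cc1ccc(O)c(O)c1)OC(=O)C1=Cc2ccc(O)c(O)c2[C@@H](C(=O)O)[C@H]1c1ccc(O)c(O)c1
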